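**Retrosynthetic overview**
1. Target 25 ⇐ 24 by hydrogenolysis (seven O-benzyl groups and one aryl bromide).
2. Ring C of the upper unit: 24 ⇐ 23 by ring expansion of a trans-3-aryl-2-(α-hydroxybenzyl)-2,3-dihydrobenzofuran (furan → pyran, 1,2-shift of the ring oxygen through an oxiranium ion). 23 ⇐ 19 + 6 by asymmetric [4+1] annulation; 19 ⇐ aryllithium of 16 + aldehyde 9 (this forms the C4–C6′ bond).
3. Ring C of the lower unit the same way: 15 ⇐ 14 (ring expansion) ⇐ 13 (hydrogenation with dynamic kinetic resolution) ⇐ 6 + 10 ([4+1] annulation).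
4. 6 ⇐ catechol 1 + amide 4; 9 and 10 ⇐ resorcinol 7 + DMF. 6 and 9 each serve both units.
5. Ring order: lower furan ring → lower pyran ring → upper furan ring → upper pyran ring; rings A and B are bought as arenes.

Assumption: the SMILES is read as fisetinidol-(4α→6′)-fisetinidol, upper unit (2R,3S,4R), lower unit (2R,3S); catechol, resorcinol and 2-chloro-N-methoxy-N-methylacetamide are bought.

**Route**

Step 1
Reactants: 1 catechol
Product: 2 1,2-bis(benzyloxy)benzene
Conditions: BnBr (2.2 equiv), K2CO3, DMF, 60 °C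
Reagents that add atoms: benzyl bromide, BrCc1ccccc1
Why: Williamson ether synthesis on both phenols; no stereocenter is formed.

Step 2
Reactants: 2 1,2-bis(benzyloxy)benzene
Product: 3 1,2-bis(benzyloxy)-4,5-dibromobenzene
Conditions: NBS (2.1 equiv), MeCN, 25 → 50 °C, dark
Reagents that add atoms: N-bromosuccinimide, O=C1CCC(=O)N1Br
Why: Electrophilic aromatic bromination, each bromine entering para to one benzyloxy group.

Step 3
Reactants: 3 1,2-bis(benzyloxy)-4,5-dibromobenzene; 4 2-chloro-N-methoxy-N-methylacetamide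
Product: 6 1-[4,5-bis(benzyloxy)-2-bromophenyl]-2-chloroethan-1-one, via arylmagnesium chloride 5 (not isolated)
Conditions: i-PrMgCl·LiCl (1.05 equiv), THF, −15 °C; then 4, −15 → 0 °C; aq. NH4Cl
Reagents that add atoms: none
Why: Br/Mg exchange stops after one bromine (the ortho-bromo Grignard reagent is stable below 0 °C) and the Weinreb ketone synthesis gives the α-chloroketone without over-addition.

Step 4
Reactants: 7 resorcinol
Product: 8 2,4-dihydroxybenzaldehyde
Conditions: POCl3, DMF, MeCN, −15 → 25 °C; then H2O, 50 °C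
Reagents that add atoms: N,N-dimethylformamide, CN(C)C=O
Why: Vilsmeier–Haack formylation, which on resorcinol goes para to one hydroxyl and ortho to the other.

Step 5
Reactants: 8 2,4-dihydroxybenzaldehyde
Product: 9 4-(benzyloxy)-2-hydroxybenzaldehyde
Conditions: BnBr (1.05 equiv), NaHCO3, KI (10 mol%), MeCN, 80 °C
Reagents that add atoms: benzyl bromide, BrCc1ccccc1
Why: Williamson ether synthesis; the 2-OH is hydrogen-bonded to the aldehyde and stays free, so only the 4-OH is alkylated.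

Step 6
Reactants: 9 4-(benzyloxy)-2-hydroxybenzaldehyde
Product: 10 5-(benzyloxy)-2-(hydroxymethyl)phenol
Conditions: NaBH4, THF/MeOH, 0 °C
Reagents that add atoms: none
Why: Borohydride reduction of the aldehyde gives the ortho-hydroxybenzyl alcohol needed as quinone methide precursor.

Step 7
Reactants: 6 1-[4,5-bis(benzyloxy)-2-bromophenyl]-2-chloroethan-1-one; 10 5-(benzyloxy)-2-(hydroxymethyl)phenol
Product: 13 rac-[4,5-bis(benzyloxy)-2-bromophenyl][6-(benzyloxy)-2,3-dihydro-1-benzofuran-2-yl]methanone, via pyridinium salt 11 (not isolated), via ortho-quinone methide 12 (not isolated)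
Conditions: 6, pyridine (1.2 equiv), MeCN, 60 °C; then 10, DBU (2.2 equiv), MeCN, 80 °C
Reagents that add atoms: none
Why: Formal [4+1] annulation of an ortho-quinone methide with a pyridinium ylide (conjugate addition, then the phenoxide displaces pyridine); the α-aryloxy ketone center is deliberately left racemic because step 8 resolves it dynamically.

Step 8
Reactants: 13 rac-[4,5-bis(benzyloxy)-2-bromophenyl][6-(benzyloxy)-2,3-dihydro-1-benzofuran-2-yl]methanone
Product: 14 (S)-[4,5-bis(benzyloxy)-2-bromophenyl][(2R)-6-(benzyloxy)-2,3-dihydro-1-benzofuran-2-yl]methanol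
Conditions: RuCl2[(S)-xylbinap][(S)-daipen] (1 mol%), t-BuOK (10 mol%), i-PrOH/THF, H2 (10 atm), 25 °C
Reagents that add atoms: none
Why: Noyori asymmetric hydrogenation with dynamic kinetic resolution; t-BuOK racemises the α-aryloxy ketone carbon faster than reduction, the catalyst fixes the carbinol as S (same facial sense as acetophenone to (R)-1-phenylethanol), and the matched substrate enantiomer is expected to give the anti product with furan C2 as R, as seen with α-alkoxy aryl ketones.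

Step 9
Reactants: 14 (S)-[4,5-bis(benzyloxy)-2-bromophenyl][(2R)-6-(benzyloxy)-2,3-dihydro-1-benzofuran-2-yl]methanol
Product: 15 (2R,3S)-7-(benzyloxy)-2-[4,5-bis(benzyloxy)-2-bromophenyl]chroman-3-ol
Conditions: TfOH (2 mol%), (CF3)2CHOH/H2O 20:1, 0.02 M, 0 → 25 °C
Reagents that add atoms: water, O
Why: Proposed new method: acid-triggered oxiranium ring expansion of a 2-(α-hydroxybenzyl)-2,3-dihydrobenzofuran to a flavan-3-ol, in which the electron-rich benzylic C–OH ionises, the furan oxygen (anti to the leaving group in the anti carbinol) bridges to an aryl-oxiranium ion and so shifts 1,2 onto the benzylic carbon with inversion (new C2, R), and water opens the ion at the former furan C2 with inversion (new C3, S, trans to the 2-aryl group, also the thermodynamic arrangement), while benzylic return only regenerates re-ionisable carbinol and the chroman-3-ol cannot re-ionise; the closest known reaction type is the tetrahydrofuran-to-tetrahydropyran ring expansion of α-sulfonyloxyalkyl tetrahydrofurans with Zn(OAc)2 and, in reverse, the ring contraction of flavan-3-ol 3-sulfonates.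

Step 10
Reactants: 15 (2R,3S)-7-(benzyloxy)-2-[4,5-bis(benzyloxy)-2-bromophenyl]chroman-3-ol
Product: 16 (2R,3S)-3,7-bis(benzyloxy)-2-[4,5-bis(benzyloxy)-2-bromophenyl]chroman
Conditions: NaH, BnBr, Bu4NI (5 mol%), THF/DMF, 0 → 25 °C
Reagents that add atoms: benzyl bromide, BrCc1ccccc1
Why: Williamson O-benzylation masks the 3-OH, which would otherwise quench the aryllithium of step 11 and add intramolecularly to the quinone methide of step 12.

Step 11
Reactants: 16 (2R,3S)-3,7-bis(benzyloxy)-2-[4,5-bis(benzyloxy)-2-bromophenyl]chroman; 9 4-(benzyloxy)-2-hydroxybenzaldehyde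
Product: 19 5-(benzyloxy)-2-[{4,5-bis(benzyloxy)-2-[(2R,3S)-3,7-bis(benzyloxy)chroman-2-yl]phenyl}(4-methylbenzenesulfonyl)methyl]phenol (both epimers at the sulfonyl carbon), via aryllithium 17 (not isolated), via diaryl carbinol 18 (not isolated)
Conditions: 16, n-BuLi (1.05 equiv), THF, −78 °C; then 9 (pre-treated with NaH in THF), −78 → 0 °C; then p-TolSO2H (4 equiv), CH2Cl2, 25 °C
Reagents that add atoms: p-toluenesulfinic acid, Cc1ccc(cc1)S(O)=O
Why: Br/Li exchange and 1,2-addition of the aryllithium to the aldehyde fix the C4–C6′ bond regiospecifically, and SN1 substitution of the doubly activated benzhydrol by sulfinate installs the leaving group for step 12; the new center is a mixture and is destroyed there.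

Step 12
Reactants: 19 the sulfone of step 11; 6 1-[4,5-bis(benzyloxy)-2-bromophenyl]-2-chloroethan-1-one
Product: 22 [(2R,3R)-6-(benzyloxy)-3-{4,5-bis(benzyloxy)-2-[(2R,3S)-3,7-bis(benzyloxy)chroman-2-yl]phenyl}-2,3-dihydro-1-benzofuran-2-yl][4,5-bis(benzyloxy)-2-bromophenyl]methanone, via quinidinium salt 20 (not isolated), via ortho-quinone methide 21 (not isolated)
Conditions: 6, 9-O-methylquinidine (1.1 equiv), NaI (10 mol%), MeCN, 50 °C; then 19, Cs2CO3 (3 equiv), CH2Cl2, 0 → 25 °C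
Reagents that add atoms: none
Why: Asymmetric formal [4+1] annulation of an ortho-quinone methide with a cinchona-derived ammonium ylide; Cs2CO3 eliminates sulfinate from 19 and deprotonates 20, the ylide adds to the methide carbon on the face set by the alkaloid (furan C3, R), and the phenoxide displaces the amine to close the trans ring (C2, R, the thermodynamically preferred epimer).

Step 13
Reactants: 22 the trans ketone of step 12
Product: 23 (S)-[(2R,3R)-6-(benzyloxy)-3-{4,5-bis(benzyloxy)-2-[(2R,3S)-3,7-bis(benzyloxy)chroman-2-yl]phenyl}-2,3-dihydro-1-benzofuran-2-yl][4,5-bis(benzyloxy)-2-bromophenyl]methanol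
Conditions: Zn(BH4)2, Et2O, −30 → 0 °C; aq. NH4Cl
Reagents that add atoms: none
Why: Chelation-controlled ketone reduction (zinc bridges the carbonyl and furan oxygens, hydride enters from the side of the C2–H) gives the anti carbinol (S); the minor epimer should also converge in step 14 because the benzylic center ionises.

Step 14
Reactants: 23 the carbinol of step 13
Product: 24 (2R,3S,4R)-7-(benzyloxy)-2-[4,5-bis(benzyloxy)-2-bromophenyl]-4-{4,5-bis(benzyloxy)-2-[(2R,3S)-3,7-bis(benzyloxy)chroman-2-yl]phenyl}chroman-3-ol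
Conditions: TfOH (2 mol%), (CF3)2CHOH/H2O 20:1, 0.01 M, 0 → 25 °C
Reagents that add atoms: water, O
Why: Proposed new method: the same oxiranium ring expansion on the 3-aryl substrate, in which furan C3 is untouched and becomes C4 (R), water enters at the former furan C2 anti to the departing ring oxygen and hence trans to the 4-aryl group (C3, S), and the ring oxygen shifts onto the benzylic carbon so that the 2-aryl group ends trans to the 3-OH (C2, R), giving the all-equatorial and thermodynamically preferred isomer; the closest known reaction type is the one named in step 9.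

Step 15
Reactants: 24 the protected dimer of step 14
Product: 25 (2R,3S,4R)-2-(3,4-dihydroxyphenyl)-4-{2-[(2R,3S)-3,7-dihydroxychroman-2-yl]-4,5-dihydroxyphenyl}chroman-3,7-diol
Conditions: H2 (1 atm), Pd(OH)2/C, NaOAc (1.5 equiv), THF/MeOH 1:1, 25 °C
Reagents that add atoms: none
Why: Catalytic hydrogenolysis removes the seven benzyl ethers and the aryl bromide in one operation (NaOAc takes up HBr); no stereocenter is touched.

**Compound list**

1 | catechol | Oc1ccccc1O | starting material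
2 | 1,2-bis(benzyloxy)benzene | c1ccc(cc1)COc1ccccc1OCc1ccccc1 | intermediate
3 | 1,2-bis(benzyloxy)-4,5-dibromobenzene | Brc1cc(OCc2ccccc2)c(OCc2ccccc2)cc1Br | intermediate
4 | 2-chloro-N-methoxy-N-methylacetamide | ClCC(=O)N(C)OC | starting material
5 | [4,5-bis(benzyloxy)-2-bromophenyl]magnesium chloride | Cl[Mg]c1cc(OCc2ccccc2)c(OCc2ccccc2)cc1Br | intermediate
6 | 1-[4,5-bis(benzyloxy)-2-bromophenyl]-2-chloroethan-1-one | ClCC(=O)c1cc(OCc2ccccc2)c(OCc2ccccc2)cc1Br | intermediate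
7 | resorcinol | Oc1cccc(O)c1 | starting material
8 | 2,4-dihydroxybenzaldehyde | O=Cc1ccc(O)cc1O | intermediate
9 | 4-(benzyloxy)-2-hydroxybenzaldehyde | O=Cc1ccc(OCc2ccccc2)cc1O | intermediate
10 | 5-(benzyloxy)-2-(hydroxymethyl)phenol | OCc1ccc(OCc2ccccc2)cc1O | intermediate
11 | 1-{2-[4,5-bis(benzyloxy)-2-bromophenyl]-2-oxoethyl}pyridinium chloride | O=C(C[n+]1ccccc1)c1cc(OCc2ccccc2)c(OCc2ccccc2)cc1Br.[Cl-] | intermediate
12 | 3-(benzyloxy)-6-methylidenecyclohexa-2,4-dien-1-one | C=C1C=CC(OCc2ccccc2)=CC1=O | intermediate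
13 | rac-[4,5-bis(benzyloxy)-2-bromophenyl][6-(benzyloxy)-2,3-dihydro-1-benzofuran-2-yl]methanone | O=C(C1Cc2ccc(OCc3ccccc3)cc2O1)c1cc(OCc2ccccc2)c(OCc2ccccc2)cc1Br | intermediate
14 | (S)-[4,5-bis(benzyloxy)-2-bromophenyl][(2R)-6-(benzyloxy)-2,3-dihydro-1-benzofuran-2-yl]methanol | C(c1ccccc1)Oc1ccc2c(c1)O[C@@H]([C@@H](O)c1cc(OCc3ccccc3)c(OCc3ccccc3)cc1Br)C2 | intermediate
15 | (2R,3S)-7-(benzyloxy)-2-[4,5-bis(benzyloxy)-2-bromophenyl]chroman-3-ol | C(c1ccccc1)Oc1ccc2c(c1)O[C@H](c1cc(OCc3ccccc3)c(OCc3ccccc3)cc1Br)[C@@H](O)C2 | intermediate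
16 | (2R,3S)-3,7-bis(benzyloxy)-2-[4,5-bis(benzyloxy)-2-bromophenyl]chroman | C(c1ccccc1)Oc1ccc2c(c1)O[C@H](c1cc(OCc3ccccc3)c(OCc3ccccc3)cc1Br)[C@@H](OCc1ccccc1)C2 | intermediate
17 | {4,5-bis(benzyloxy)-2-[(2R,3S)-3,7-bis(benzyloxy)chroman-2-yl]phenyl}lithium | C(c1ccccc1)Oc1ccc2c(c1)O[C@H](c1cc(OCc3ccccc3)c(OCc3ccccc3)cc1[Li])[C@@H](OCc1ccccc1)C2 | intermediate
18 | {4,5-bis(benzyloxy)-2-[(2R,3S)-3,7-bis(benzyloxy)chroman-2-yl]phenyl}[4-(benzyloxy)-2-hydroxyphenyl]methanol (both carbinol epimers) | C(c1ccccc1)Oc1ccc2c(c1)O[C@H](c1cc(OCc3ccccc3)c(OCc3ccccc3)cc1C(O)c1ccc(OCc3ccccc3)cc1O)[C@@H](OCc1ccccc1)C2 | intermediate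
19 | 5-(benzyloxy)-2-[{4,5-bis(benzyloxy)-2-[(2R,3S)-3,7-bis(benzyloxy)chroman-2-yl]phenyl}(4-methylbenzenesulfonyl)methyl]phenol (both epimers at the sulfonyl carbon) | C(c1ccccc1)Oc1ccc2c(c1)O[C@H](c1cc(OCc3ccccc3)c(OCc3ccccc3)cc1C(c1ccc(OCc3ccccc3)cc1O)S(=O)(=O)c1ccc(C)cc1)[C@@H](OCc1ccccc1)C2 | intermediate
20 | 1-{2-[4,5-bis(benzyloxy)-2-bromophenyl]-2-oxoethyl}-9-O-methylquinidinium chloride (quaternised at the quinuclidine nitrogen) | COc1ccc2nccc(c2c1)[C@@H]([C@H]3C[C@@H]4CC[N+]3(CC(=O)c3cc(OCc5ccccc5)c(OCc5ccccc5)cc3Br)C[C@@H]4C=C)OC.[Cl-] | intermediate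
21 | 3-(benzyloxy)-6-({4,5-bis(benzyloxy)-2-[(2R,3S)-3,7-bis(benzyloxy)chroman-2-yl]phenyl}methylidene)cyclohexa-2,4-dien-1-one | C(c1ccccc1)Oc1ccc2c(c1)O[C@H](c1cc(OCc3ccccc3)c(OCc3ccccc3)cc1C=C1C=CC(OCc3ccccc3)=CC1=O)[C@@H](OCc1ccccc1)C2 | intermediate
22 | [(2R,3R)-6-(benzyloxy)-3-{4,5-bis(benzyloxy)-2-[(2R,3S)-3,7-bis(benzyloxy)chroman-2-yl]phenyl}-2,3-dihydro-1-benzofuran-2-yl][4,5-bis(benzyloxy)-2-bromophenyl]methanone | C(c1ccccc1)Oc1ccc2c(c1)O[C@H](c1cc(OCc3ccccc3)c(OCc3ccccc3)cc1[C@@H]1c3ccc(OCc4ccccc4)cc3O[C@H]1C(=O)c1cc(OCc3ccccc3)c(OCc3ccccc3)cc1Br)[C@@H](OCc1ccccc1)C2 | intermediate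
23 | (S)-[(2R,3R)-6-(benzyloxy)-3-{4,5-bis(benzyloxy)-2-[(2R,3S)-3,7-bis(benzyloxy)chroman-2-yl]phenyl}-2,3-dihydro-1-benzofuran-2-yl][4,5-bis(benzyloxy)-2-bromophenyl]methanol | C(c1ccccc1)Oc1ccc2c(c1)O[C@H](c1cc(OCc3ccccc3)c(OCc3ccccc3)cc1[C@@H]1c3ccc(OCc4ccccc4)cc3O[C@H]1[C@@H](O)c1cc(OCc3ccccc3)c(OCc3ccccc3)cc1Br)[C@@H](OCc1ccccc1)C2 | intermediate
24 | (2R,3S,4R)-7-(benzyloxy)-2-[4,5-bis(benzyloxy)-2-bromophenyl]-4-{4,5-bis(benzyloxy)-2-[(2R,3S)-3,7-bis(benzyloxy)chroman-2-yl]phenyl}chroman-3-ol | C(c1ccccc1)Oc1ccc2c(c1)O[C@H](c1cc(OCc3ccccc3)c(OCc3ccccc3)cc1[C@@H]1c3ccc(OCc4ccccc4)cc3O[C@H](c3cc(OCc4ccccc4)c(OCc4ccccc4)cc3Br)[C@H]1O)[C@@H](OCc1ccccc1)C2 | intermediate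
25 | (2R,3S,4R)-2-(3,4-dihydroxyphenyl)-4-{2-[(2R,3S)-3,7-dihydroxychroman-2-yl]-4,5-dihydroxyphenyl}chroman-3,7-diol | Oc1ccc2c(c1)O[C@H](c1cc(O)c(O)cc1[C@@H]1c3ccc(O)cc3O[C@H](c3ccc(O)c(O)c3)[C@H]1O)[C@@H](O)C2 | target

**Step count and risks**

Total: 15 steps. Longest linear sequence: 12 steps (steps 1, 2, 3, 7, 8, 9, 10, 11, 12, 13, 14, 15, from catechol).

Steps most likely to fail:

Step 9 (proposed ring expansion, lower unit). The benzylic ion may eliminate to a 2-benzylbenzofuran, or return to carbinol faster than water opens the oxiranium ion at the furan carbon. The fallback uses known chemistry, sets out from 13 and comes back at 15, and also bypasses step 8. SmI2 (THF/MeOH, −78 °C) cleaves the α-aryloxy ketone C–O bond of 13 to 1-[4,5-bis(benzyloxy)-2-bromophenyl]-3-[4-(benzyloxy)-2-hydroxyphenyl]propan-1-one F1. TsOH (cat.) in toluene at 80 °C cyclodehydrates this to the enol ether 7-(benzyloxy)-2-[4,5-bis(benzyloxy)-2-bromophenyl]-4H-chromene F2. Asymmetric hydroboration with monoisopinocampheylborane (IpcBH2, enantiomer chosen in a test run) followed by NaOH/H2O2 adds H and B syn across C2=C3 with boron at C3, which gives the 2,3-trans alcohol 15.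

Step 12 (asymmetric [4+1] annulation on a hindered, ortho-substituted quinone methide). The facial control by the alkaloid is untested on this substrate; if the quinidine salt gives the wrong face, the quinine-derived pseudoenantiomer is the first change. The fallback changes the approach, sets out from 18 (step 11 stopped before the sulfinic acid quench and 18 isolated) and 6, and comes back at 22. N,N′-ditosylhydrazine and DBU (THF, 0 °C) convert 6 into 1-[4,5-bis(benzyloxy)-2-bromophenyl]-2-diazoethan-1-one F3. A BINOL-derived chiral phosphoric acid (5 mol%, CHCl3, 25 °C) dehydrates 18 to quinone methide 21 and steers the addition of F3 to it; ring closure with loss of N2 gives the cis ketone [(2S,3R)-6-(benzyloxy)-3-{4,5-bis(benzyloxy)-2-[(2R,3S)-3,7-bis(benzyloxy)chroman-2-yl]phenyl}-2,3-dihydro-1-benzofuran-2-yl][4,5-bis(benzyloxy)-2-bromophenyl]methanone F4. DBU (CH2Cl2, 25 °C) epimerises C2 to the trans ketone 22.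

Step 14 (proposed ring expansion, upper unit). This is the hardest case, because water must open the oxiranium ion at a carbon flanked by a diarylmethine. The fallback uses known chemistry, sets out from 22 and comes back at 24. SmI2 (THF/MeOH, −78 °C) cleaves the furan C–O bond next to the ketone to (3R)-1-[4,5-bis(benzyloxy)-2-bromophenyl]-3-[4-(benzyloxy)-2-hydroxyphenyl]-3-{4,5-bis(benzyloxy)-2-[(2R,3S)-3,7-bis(benzyloxy)chroman-2-yl]phenyl}propan-1-one F5, with the diarylmethine center intact. TsOH (cat.) in toluene at 80 °C closes it to (4R)-7-(benzyloxy)-2-[4,5-bis(benzyloxy)-2-bromophenyl]-4-{4,5-bis(benzyloxy)-2-[(2R,3S)-3,7-bis(benzyloxy)chroman-2-yl]phenyl}-4H-chromene F6. BH3·SMe2 then NaOH/H2O2 adds to the face anti to the 4-aryl group with boron at C3, so the 3-OH ends trans to both aryl groups, which is 24.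

**Further compounds**

F1 | step 9 | 1-[4,5-bis(benzyloxy)-2-bromophenyl]-3-[4-(benzyloxy)-2-hydroxyphenyl]propan-1-one | O=C(CCc1ccc(OCc2ccccc2)cc1O)c1cc(OCc2ccccc2)c(OCc2ccccc2)cc1Br
F2 | step 9 | 7-(benzyloxy)-2-[4,5-bis(benzyloxy)-2-bromophenyl]-4H-chromene | C1C=C(c2cc(OCc3ccccc3)c(OCc3ccccc3)cc2Br)Oc2cc(OCc3ccccc3)ccc12
F3 | step 12 | 1-[4,5-bis(benzyloxy)-2-bromophenyl]-2-diazoethan-1-one | [N-]=[N+]=CC(=O)c1cc(OCc2ccccc2)c(OCc2ccccc2)cc1Br
F4 | step 12 | [(2S,3R)-6-(benzyloxy)-3-{4,5-bis(benzyloxy)-2-[(2R,3S)-3,7-bis(benzyloxy)chroman-2-yl]phenyl}-2,3-dihydro-1-benzofuran-2-yl][4,5-bis(benzyloxy)-2-bromophenyl]methanone | C(c1ccccc1)Oc1ccc2c(c1)O[C@H](c1cc(OCc3ccccc3)c(OCc3ccccc3)cc1[C@@H]1c3ccc(OCc4ccccc4)cc3O[C@@H]1C(=O)c1cc(OCc3ccccc3)c(OCc3ccccc3)cc1Br)[C@@H](OCc1ccccc1)C2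
F5 | step 14 | (3R)-1-[4,5-bis(benzyloxy)-2-bromophenyl]-3-[4-(benzyloxy)-2-hydroxyphenyl]-3-{4,5-bis(benzyloxy)-2-[(2R,3S)-3,7-bis(benzyloxy)chroman-2-yl]phenyl}propan-1-one | C(c1ccccc1)Oc1ccc2c(c1)O[C@H](c1cc(OCc3ccccc3)c(OCc3ccccc3)cc1[C@@H](CC(=O)c1cc(OCc3ccccc3)c(OCc3ccccc3)cc1Br)c1ccc(OCc3ccccc3)cc1O)[C@@H](OCc1ccccc1)C2
F6 | step 14 | (4R)-7-(benzyloxy)-2-[4,5-bis(benzyloxy)-2-bromophenyl]-4-{4,5-bis(benzyloxy)-2-[(2R,3S)-3,7-bis(benzyloxy)chroman-2-yl]phenyl}-4H-chromene | C(c1ccccc1)Oc1ccc2c(c1)O[C@H](c1cc(OCc3ccccc3)c(OCc3ccccc3)cc1[C@H]1C=C(c3cc(OCc4ccccc4)c(OCc4ccccc4)cc3Br)Oc3cc(OCc4ccccc4)ccc13)[C@@H](OCc1ccccc1)C2
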